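Ring B of the tetralin is opened at its only unfunctionalised bond, C2–C3, which lies between the two benzylic stereocentres C1 (methyl) and C4 (side chain) in their trans-1,4 relation. Ring-closing metathesis of an ortho-dialkenyl arene, propenyl on C1 and vinyl on C4, recloses ring B in one operation without touching either centre. The diene already carries C1, C4, C11 and C15: C1 comes from a chirality-transfer aromatic Claisen rearrangement, C4 and C11 from a boron-controlled ester-enolate Claisen rearrangement, C15 from the Roche ester through an alkyl–alkyl Suzuki coupling. The catechol and the primary alcohol travel as benzyl ethers.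

Key step: step 16

Numbering used: ring A is the arene; ring B carries C1 (methyl-bearing) to C4 (chain-bearing); the side chain runs from C11 (methine on C4) to C16 (CH2OH). The target is (1R,4S,11S,15S).

Assumption: in step 9 the (4R,5R)-controller is taken to give the (2R,3S)-acid; the sense is checked on the first run, and the equally available (4S,5S)-antipode is used if it proves opposite.

Step 1
Reactants: 1 racemic (E)-pent-3-en-2-ol
Product: 2 (2R,3E)-pent-3-en-2-yl acetate
Conditions: Candida antarctica lipase B (immobilised), vinyl acetate, hexane, 25 °C, stopped near 45% conversion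
Reagents that add atoms: vinyl acetate, CC(=O)OC=C
Why: Lipase-catalysed kinetic resolution by transesterification, in which this enzyme acylates the (R)-enantiomer of secondary methyl carbinols far faster, so that stopping short of half conversion should give the (R)-acetate in high enantiomeric purity while the (S)-alcohol stays unacylated and is removed.

Step 2
Reactants: 2 (2R,3E)-pent-3-en-2-yl acetate
Product: 3 (2R,3E)-pent-3-en-2-ol
Conditions: K2CO3 (cat.), MeOH, 20 °C
Reagents that add atoms: none
Why: Base-catalysed methanolysis cleaves the acetate at the acyl carbon, so the C–O stereocentre is not touched.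

Step 3
Reactants: 4 methyl 2,3-dihydroxybenzoate
Product: 5 methyl 5-bromo-2,3-dihydroxybenzoate
Conditions: Br2 (1.0 equiv), AcOH, 20 °C
Reagents that add atoms: bromine, BrBr
Why: Electrophilic aromatic bromination should go to position 5, which is para to the 2-hydroxyl and meta to the ester, whereas positions 4 and 6 are para and ortho to the deactivating ester.

Step 4
Reactants: 5 methyl 5-bromo-2,3-dihydroxybenzoate; 3 (2R,3E)-pent-3-en-2-ol
Product: 6 methyl 5-bromo-2-hydroxy-3-{[(2S,3E)-pent-3-en-2-yl]oxy}benzoate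
Conditions: PPh3, diisopropyl azodicarboxylate, THF, 0 °C to 20 °C
Reagents that add atoms: none
Why: Mitsunobu etherification, in which the 2-hydroxyl is held in a hydrogen bond to the ester carbonyl and flanked on both sides so that the 3-hydroxyl should react, and SN2 displacement of the oxyphosphonium group inverts the carbinol centre to the (S)-ether.

Step 5
Reactants: 6 methyl 5-bromo-2-hydroxy-3-{[(2S,3E)-pent-3-en-2-yl]oxy}benzoate
Product: 7 methyl 5-bromo-2,3-dihydroxy-4-[(2R,3E)-pent-3-en-2-yl]benzoate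
Conditions: PhNEt2, 150 °C, degassed, sealed tube
Reagents that add atoms: none
Why: Aromatic Claisen rearrangement ([3,3]) into the only free ortho position, through a chair with the carbinol methyl equatorial, passes the ether chirality suprafacially across the allyl unit and should give the (R)-benzylic centre (C1 of the target) with an E-propenyl group.

Step 6
Reactants: 7 methyl 5-bromo-2,3-dihydroxy-4-[(2R,3E)-pent-3-en-2-yl]benzoate
Product: 8 methyl 2,3-bis(benzyloxy)-5-bromo-4-[(2R,3E)-pent-3-en-2-yl]benzoate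
Conditions: BnBr (2.5 equiv), K2CO3, DMF, 60 °C, argon
Reagents that add atoms: benzyl bromide, BrCc1ccccc1
Why: Williamson ether synthesis under carbonate in DMF alkylates both the free and the hydrogen-bonded phenol and is far too weakly basic to touch the benzylic, allylic C–H of the new stereocentre.

Step 7
Reactants: 8 methyl 2,3-bis(benzyloxy)-5-bromo-4-[(2R,3E)-pent-3-en-2-yl]benzoate; 9 (E)-3-(tributylstannyl)prop-2-en-1-ol
Product: 10 methyl 2,3-bis(benzyloxy)-5-[(1E)-3-hydroxyprop-1-en-1-yl]-4-[(2R,3E)-pent-3-en-2-yl]benzoate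
Conditions: Pd(P(t-Bu)3)2 (5 mol%), CuI (10 mol%), CsF (2 equiv), DMF, 45 °C
Reagents that add atoms: none
Why: Stille coupling with a bulky electron-rich phosphine for the ortho-substituted aryl bromide and copper/fluoride acceleration of transmetalation should transfer the alkenyl group with retention of the E geometry and tolerate the free alcohol.

Step 8
Reactants: 10 methyl 2,3-bis(benzyloxy)-5-[(1E)-3-hydroxyprop-1-en-1-yl]-4-[(2R,3E)-pent-3-en-2-yl]benzoate; 11 propionyl chloride
Product: 12 methyl 2,3-bis(benzyloxy)-4-[(2R,3E)-pent-3-en-2-yl]-5-[(1E)-3-(propanoyloxy)prop-1-en-1-yl]benzoate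
Conditions: Et3N, DMAP (cat.), CH2Cl2, 0 °C
Reagents that add atoms: none
Why: Nucleophile-catalysed acylation of an unhindered primary allylic alcohol by an acid chloride is fast at 0 °C and leaves every other group alone.

Step 9
Reactants: 12 methyl 2,3-bis(benzyloxy)-4-[(2R,3E)-pent-3-en-2-yl]-5-[(1E)-3-(propanoyloxy)prop-1-en-1-yl]benzoate
Product: 14 (2R,3S)-3-{3,4-bis(benzyloxy)-5-(methoxycarbonyl)-2-[(2R,3E)-pent-3-en-2-yl]phenyl}-2-methylpent-4-enoic acid, via Z(O) boron ketene acetal 13 (not isolated)
Conditions: (4R,5R)-2-bromo-1,3-bis{[3,5-bis(trifluoromethyl)phenyl]sulfonyl}-4,5-diphenyl-1,3,2-diazaborolidine (1.3 equiv, prepared separately), i-Pr2NEt, CH2Cl2, −78 °C, then −20 to 4 °C; aqueous work-up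
Reagents that add atoms: none
Why: Enantioselective Ireland–Claisen rearrangement of a boron ester enolate, in which the hindered amine in CH2Cl2 should give the Z(O) enolate, the chair transition state with the E-alkene then gives the syn C4/C11 pair, and the C2-symmetric sulfonamide ligand on boron blocks one enolate face and so fixes the absolute sense of both new centres.

Step 10
Reactants: 14 (2R,3S)-3-{3,4-bis(benzyloxy)-5-(methoxycarbonyl)-2-[(2R,3E)-pent-3-en-2-yl]phenyl}-2-methylpent-4-enoic acid
Product: 16 methyl 2,3-bis(benzyloxy)-5-[(3S,4R)-5-hydroxy-4-methylpent-1-en-3-yl]-4-[(2R,3E)-pent-3-en-2-yl]benzoate, via isobutyl carbonic mixed anhydride 15 (not isolated)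
Conditions: i-BuOCOCl, N-methylmorpholine, THF, −15 °C; then NaBH4, H2O, 0 °C
Reagents that add atoms: none
Why: Mixed-anhydride activation followed by borohydride reduction reduces only the activated acyl group, sparing the methyl benzoate and both alkenes (which borane would hydroborate), and the cold, weakly basic activation should not epimerise C11.

Step 11
Reactants: 16 methyl 2,3-bis(benzyloxy)-5-[(3S,4R)-5-hydroxy-4-methylpent-1-en-3-yl]-4-[(2R,3E)-pent-3-en-2-yl]benzoate
Product: 17 methyl 2,3-bis(benzyloxy)-5-[(3S,4R)-5-bromo-4-methylpent-1-en-3-yl]-4-[(2R,3E)-pent-3-en-2-yl]benzoate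
Conditions: CBr4, PPh3, CH2Cl2, 0 °C
Reagents that add atoms: carbon tetrabromide, BrC(Br)(Br)Br
Why: Appel reaction converts the primary alcohol into the bromide by SN2 displacement at a CH2 group under neutral conditions, so no stereocentre is involved.

Step 12
Reactants: 18 methyl (R)-3-hydroxy-2-methylpropanoate (Roche ester)
Product: 19 methyl (R)-3-(benzyloxy)-2-methylpropanoate
Conditions: benzyl 2,2,2-trichloroacetimidate, TfOH (cat.), CH2Cl2/cyclohexane, 20 °C
Reagents that add atoms: benzyl 2,2,2-trichloroacetimidate, ClC(Cl)(Cl)C(=N)OCc1ccccc1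
Why: Acid-catalysed O-benzylation with the trichloroacetimidate avoids base, so the β-hydroxy ester neither eliminates nor racemises.

Step 13
Reactants: 19 methyl (R)-3-(benzyloxy)-2-methylpropanoate
Product: 20 (R)-3-(benzyloxy)-2-methylpropanal
Conditions: i-Bu2AlH (1.1 equiv), CH2Cl2, −78 °C; sodium potassium tartrate work-up; used crude at once
Reagents that add atoms: none
Why: Partial reduction of the ester stops at the aluminium hemiacetal, which is stable at −78 °C and gives the aldehyde only on work-up, and immediate use limits enolisation at the α-centre.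

Step 14
Reactants: 20 (R)-3-(benzyloxy)-2-methylpropanal
Product: 21 (S)-{[(2-methylbut-3-en-1-yl)oxy]methyl}benzene
Conditions: Ph3PCH3Br, KN(SiMe3)2, THF, −78 °C to 0 °C
Reagents that add atoms: methyltriphenylphosphonium bromide, C[P+](c1ccccc1)(c1ccccc1)c1ccccc1.[Br-]
Why: Wittig methylenation with the preformed non-stabilised ylide is fast on this unhindered aldehyde at low temperature, which should outrun epimerisation of the α-stereocentre (C15).

Step 15
Reactants: 21 (S)-{[(2-methylbut-3-en-1-yl)oxy]methyl}benzene; 17 methyl 2,3-bis(benzyloxy)-5-[(3S,4R)-5-bromo-4-methylpent-1-en-3-yl]-4-[(2R,3E)-pent-3-en-2-yl]benzoate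
Product: 23 methyl 2,3-bis(benzyloxy)-5-[(3S,4S,8S)-9-(benzyloxy)-4,8-dimethylnon-1-en-3-yl]-4-[(2R,3E)-pent-3-en-2-yl]benzoate, via B-alkyl-9-BBN adduct 22 (not isolated)
Conditions: 21 (slight excess over boron hydride), 9-BBN, THF, 20 °C; then 17, Pd(OAc)2 (5 mol%), PCy3 (10 mol%), K3PO4·H2O, THF, 20 to 40 °C
Reagents that add atoms: none
Why: Anti-Markovnikov hydroboration of the terminal alkene followed by alkyl–alkyl Suzuki–Miyaura coupling, in which the electron-rich trialkylphosphine allows SN2-type oxidative addition at the primary C–Br bond and transmetalation of the hydroxide-activated borane should outpace β-hydride elimination, joins C12 to C13 without touching a stereocentre.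

Step 16
Reactants: 23 methyl 2,3-bis(benzyloxy)-5-[(3S,4S,8S)-9-(benzyloxy)-4,8-dimethylnon-1-en-3-yl]-4-[(2R,3E)-pent-3-en-2-yl]benzoate
Product: 24 methyl (5R,8R)-3,4-bis(benzyloxy)-8-[(2S,6S)-7-(benzyloxy)-6-methylheptan-2-yl]-5-methyl-5,8-dihydronaphthalene-2-carboxylate
Conditions: RuCl2(=CHPh)(H2IMes)(PCy3) (second-generation Grubbs catalyst, 5 mol%), 1,4-benzoquinone (10 mol%), CH2Cl2 (5 mM), 40 °C; then ethyl vinyl ether
Reagents that add atoms: none
Why: The ruthenium benzylidene exchanges onto the unhindered vinyl group on C4, the new alkylidene adds across the propenyl group on C1 in a [2+2] cycloaddition, and cycloreversion of the ruthenacyclobutane gives the C2=C3 double bond with loss of volatile propene, which drives the reaction. The closest known reaction type is ring-closing olefin metathesis of 1,2-dialkenylbenzenes to 1,4-dihydronaphthalenes. Ring B closes as a six-membered carbocycle by joining two olefin termini held ortho to each other on ring A, so the effective molarity is high and modest dilution should suffice against cross-metathesis. No stereocentre is formed: C1 and C4 are already fixed, so their trans relation is not a selectivity question of the closure (the descriptor at C4 changes from S to R only because the ring alkene changes the priorities). The selectivity needed is closure without double-bond migration through the benzylic and allylic hydrogens on C1 and C4; this is secured by the fast six-membered closure, the hydride scavenger 1,4-benzoquinone, a short reaction time and quenching of the catalyst before concentration. Ester, benzyl ethers and arene are inert to the catalyst, and no other alkene is present.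

Step 17
Reactants: 24 methyl (5R,8R)-3,4-bis(benzyloxy)-8-[(2S,6S)-7-(benzyloxy)-6-methylheptan-2-yl]-5-methyl-5,8-dihydronaphthalene-2-carboxylate
Product: 25 methyl (5R,8S)-3,4-bis(benzyloxy)-8-[(2S,6S)-7-(benzyloxy)-6-methylheptan-2-yl]-5-methyl-5,6,7,8-tetrahydronaphthalene-2-carboxylate
Conditions: 4-methylbenzenesulfonohydrazide (excess, in portions), NaOAc, DME/H2O, 85 °C
Reagents that add atoms: none
Why: Diimide reduction transfers two hydrogens to the cis-disubstituted ring alkene in a concerted, metal-free step, so no allylic migration can scramble C1 or C4, and ester, benzyl ethers and arene are not reduced.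

Step 18
Reactants: 25 methyl (5R,8S)-3,4-bis(benzyloxy)-8-[(2S,6S)-7-(benzyloxy)-6-methylheptan-2-yl]-5-methyl-5,6,7,8-tetrahydronaphthalene-2-carboxylate
Product: 26 methyl (5R,8S)-3,4-dihydroxy-8-[(2S,6S)-7-hydroxy-6-methylheptan-2-yl]-5-methyl-5,6,7,8-tetrahydronaphthalene-2-carboxylate (CNP0135649.1)
Conditions: H2 (1 atm), Pd/C (10%), EtOAc/MeOH, 20 °C
Reagents that add atoms: none
Why: Catalytic hydrogenolysis cleaves the two aryl benzyl ethers and the alkyl benzyl ether in one operation; with ring B already saturated no isomerisation is possible, and the methyl ester is stable.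

Compound list
1 | racemic (E)-pent-3-en-2-ol | C/C=C/C(C)O | starting material
2 | (2R,3E)-pent-3-en-2-yl acetate | CC(=O)O[C@H](C)/C=C/C | intermediate
3 | (2R,3E)-pent-3-en-2-ol | O[C@H](C)/C=C/C | intermediate
4 | methyl 2,3-dihydroxybenzoate | COC(=O)c1cccc(O)c1O | starting material
5 | methyl 5-bromo-2,3-dihydroxybenzoate | COC(=O)c1cc(Br)cc(O)c1O | intermediate
6 | methyl 5-bromo-2-hydroxy-3-{[(2S,3E)-pent-3-en-2-yl]oxy}benzoate | COC(=O)c1cc(Br)cc(O[C@@H](C)/C=C/C)c1O | intermediate
7 | methyl 5-bromo-2,3-dihydroxy-4-[(2R,3E)-pent-3-en-2-yl]benzoate | COC(=O)c1cc(Br)c([C@H](C)/C=C/C)c(O)c1O | intermediate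
8 | methyl 2,3-bis(benzyloxy)-5-bromo-4-[(2R,3E)-pent-3-en-2-yl]benzoate | COC(=O)c1cc(Br)c([C@H](C)/C=C/C)c(OCc2ccccc2)c1OCc1ccccc1 | intermediate
9 | (E)-3-(tributylstannyl)prop-2-en-1-ol | OC/C=C/[Sn](CCCC)(CCCC)CCCC | starting material
10 | methyl 2,3-bis(benzyloxy)-5-[(1E)-3-hydroxyprop-1-en-1-yl]-4-[(2R,3E)-pent-3-en-2-yl]benzoate | COC(=O)c1cc(/C=C/CO)c([C@H](C)/C=C/C)c(OCc2ccccc2)c1OCc1ccccc1 | intermediate
11 | propionyl chloride | CCC(Cl)=O | starting material
12 | methyl 2,3-bis(benzyloxy)-4-[(2R,3E)-pent-3-en-2-yl]-5-[(1E)-3-(propanoyloxy)prop-1-en-1-yl]benzoate | COC(=O)c1cc(/C=C/COC(=O)CC)c([C@H](C)/C=C/C)c(OCc2ccccc2)c1OCc1ccccc1 | intermediate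
13 | Z(O) boron ketene acetal of 12 with the (4R,5R)-diazaborolidine (not isolated) | COC(=O)c1cc(/C=C/CO/C(=C/C)OB2N(S(=O)(=O)c3cc(cc(c3)C(F)(F)F)C(F)(F)F)[C@H](c3ccccc3)[C@@H](c3ccccc3)N2S(=O)(=O)c3cc(cc(c3)C(F)(F)F)C(F)(F)F)c([C@H](C)/C=C/C)c(OCc2ccccc2)c1OCc1ccccc1 | intermediate
14 | (2R,3S)-3-{3,4-bis(benzyloxy)-5-(methoxycarbonyl)-2-[(2R,3E)-pent-3-en-2-yl]phenyl}-2-methylpent-4-enoic acid | COC(=O)c1cc([C@@H](C=C)[C@@H](C)C(O)=O)c([C@H](C)/C=C/C)c(OCc2ccccc2)c1OCc1ccccc1 | intermediate
15 | isobutyl carbonic mixed anhydride of 14 (not isolated) | COC(=O)c1cc([C@@H](C=C)[C@@H](C)C(=O)OC(=O)OCC(C)C)c([C@H](C)/C=C/C)c(OCc2ccccc2)c1OCc1ccccc1 | intermediate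
16 | methyl 2,3-bis(benzyloxy)-5-[(3S,4R)-5-hydroxy-4-methylpent-1-en-3-yl]-4-[(2R,3E)-pent-3-en-2-yl]benzoate | COC(=O)c1cc([C@@H](C=C)[C@@H](C)CO)c([C@H](C)/C=C/C)c(OCc2ccccc2)c1OCc1ccccc1 | intermediate
17 | methyl 2,3-bis(benzyloxy)-5-[(3S,4R)-5-bromo-4-methylpent-1-en-3-yl]-4-[(2R,3E)-pent-3-en-2-yl]benzoate | COC(=O)c1cc([C@@H](C=C)[C@@H](C)CBr)c([C@H](C)/C=C/C)c(OCc2ccccc2)c1OCc1ccccc1 | intermediate
18 | methyl (R)-3-hydroxy-2-methylpropanoate (Roche ester) | COC(=O)[C@H](C)CO | starting material
19 | methyl (R)-3-(benzyloxy)-2-methylpropanoate | COC(=O)[C@H](C)COCc1ccccc1 | intermediate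
20 | (R)-3-(benzyloxy)-2-methylpropanal | O=C[C@H](C)COCc1ccccc1 | intermediate
21 | (S)-{[(2-methylbut-3-en-1-yl)oxy]methyl}benzene | C=C[C@H](C)COCc1ccccc1 | intermediate
22 | 9-[(3S)-4-(benzyloxy)-3-methylbutyl]-9-borabicyclo[3.3.1]nonane (not isolated) | C(C[C@H](C)COCc1ccccc1)B1C2CCCC1CCC2 | intermediate
23 | methyl 2,3-bis(benzyloxy)-5-[(3S,4S,8S)-9-(benzyloxy)-4,8-dimethylnon-1-en-3-yl]-4-[(2R,3E)-pent-3-en-2-yl]benzoate | COC(=O)c1cc([C@@H](C=C)[C@@H](C)CCC[C@H](C)COCc2ccccc2)c([C@H](C)/C=C/C)c(OCc2ccccc2)c1OCc1ccccc1 | intermediate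
24 | methyl (5R,8R)-3,4-bis(benzyloxy)-8-[(2S,6S)-7-(benzyloxy)-6-methylheptan-2-yl]-5-methyl-5,8-dihydronaphthalene-2-carboxylate | COC(=O)c1cc2c(c(OCc3ccccc3)c1OCc1ccccc1)[C@H](C)C=C[C@H]2[C@@H](C)CCC[C@H](C)COCc1ccccc1 | intermediate
25 | methyl (5R,8S)-3,4-bis(benzyloxy)-8-[(2S,6S)-7-(benzyloxy)-6-methylheptan-2-yl]-5-methyl-5,6,7,8-tetrahydronaphthalene-2-carboxylate | COC(=O)c1cc2c(c(OCc3ccccc3)c1OCc1ccccc1)[C@H](C)CC[C@H]2[C@@H](C)CCC[C@H](C)COCc1ccccc1 | intermediate
26 | methyl (5R,8S)-3,4-dihydroxy-8-[(2S,6S)-7-hydroxy-6-methylheptan-2-yl]-5-methyl-5,6,7,8-tetrahydronaphthalene-2-carboxylate | COC(=O)c1cc2c(c(O)c1O)[C@H](C)CC[C@H]2[C@@H](C)CCC[C@H](C)CO | target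

Total step count: 18. Longest linear sequence: 14 steps (steps 1, 2, 4 to 11 and 15 to 18).

Steps most likely to fail

Step 9. Enolisation under the Z(O)-selective conditions may be incomplete or unselective, and the controller may discriminate the enolate faces poorly, or in the unexpected sense, on this ortho-substituted cinnamyl ester. Either would give the wrong C4/C11 diastereomers; the rearrangement may also be slow. The fallback replaces reagent control by chirality transfer from a C–O stereocentre. Setting out from 8, Stille coupling as in step 7 with (2R,3E)-4-(tributylstannyl)but-3-en-2-ol F1, made by radical hydrostannation of commercial (R)-but-3-yn-2-ol (Bu3SnH, AIBN), gives the secondary allylic alcohol F2. Propionylation with 11 gives the propionate F3. LiN(i-Pr)2 in THF/DMPU at −78 °C and then Me3SiCl give the Z silyl ketene acetal F4, which rearranges on warming through a chair with the carbinol methyl equatorial. The existing stereocentre thereby dictates both new centres, and the acid F5 carries an E-propenyl group on C4. Reduction through the mixed anhydride F6 gives the alcohol F7, Appel bromination gives the bromide F8, and coupling with 22 as in step 15 gives the diene F9. Ring-closing metathesis of F9 under the conditions of step 16 expels but-2-ene and comes back to the route at 24.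

Step 15. Oxidative addition of zerovalent palladium into the β-branched primary C–Br bond may be slow, so that β-hydride elimination of the alkylpalladium and loss of the borane take over. The fallback reverses the polarity of the coupling (Negishi). Setting out from 21, hydroboration to 22 and oxidation (NaOH, H2O2) give (S)-4-(benzyloxy)-3-methylbutan-1-ol F10, and CBr4/PPh3 gives the unbranched bromide F11. Bromide 17 is converted with zinc dust (I2 cat., DMA, 70 °C) into the alkylzinc bromide F12. F12 and F11 are coupled with PdCl2(IPr)(3-chloropyridine) (IPr = 1,3-bis(2,6-diisopropylphenyl)imidazol-2-ylidene) and LiBr in THF/NMP at 20 °C, where oxidative addition takes place at an unhindered C–Br bond, and the sequence comes back at 23.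

Step 4. Etherification may occur at the chelated 2-hydroxyl or at both hydroxyls instead of the 3-hydroxyl alone. The fallback locks the 2-hydroxyl and the carboxyl group together. Setting out from 5, saponification (LiOH, THF/H2O) gives 5-bromo-2,3-dihydroxybenzoic acid F13. Acetone, (CF3CO)2O and CF3CO2H give 6-bromo-8-hydroxy-2,2-dimethyl-4H-1,3-benzodioxin-4-one F14, in which only the 3-hydroxyl is free. Mitsunobu reaction with 3 gives the ether F15, and NaOMe in MeOH opens the dioxinone to the methyl salicylate, coming back at 6.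

Further compounds
F1 | step 9 | (2R,3E)-4-(tributylstannyl)but-3-en-2-ol | C[C@@H](O)/C=C/[Sn](CCCC)(CCCC)CCCC
F2 | step 9 | methyl 2,3-bis(benzyloxy)-5-[(1E,3R)-3-hydroxybut-1-en-1-yl]-4-[(2R,3E)-pent-3-en-2-yl]benzoate | COC(=O)c1cc(/C=C/[C@@H](C)O)c([C@H](C)/C=C/C)c(OCc2ccccc2)c1OCc1ccccc1
F3 | step 9 | propionate of F2 | COC(=O)c1cc(/C=C/[C@@H](C)OC(=O)CC)c([C@H](C)/C=C/C)c(OCc2ccccc2)c1OCc1ccccc1
F4 | step 9 | Z trimethylsilyl ketene acetal of F3 | COC(=O)c1cc(/C=C/[C@@H](C)O/C(=C/C)O[Si](C)(C)C)c([C@H](C)/C=C/C)c(OCc2ccccc2)c1OCc1ccccc1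
F5 | step 9 | (2R,3S,4E)-3-aryl-2-methylhex-4-enoic acid, the C4-propenyl analogue of 14 | COC(=O)c1cc([C@@H](/C=C/C)[C@@H](C)C(O)=O)c([C@H](C)/C=C/C)c(OCc2ccccc2)c1OCc1ccccc1
F6 | step 9 | isobutyl carbonic mixed anhydride of F5 | COC(=O)c1cc([C@@H](/C=C/C)[C@@H](C)C(=O)OC(=O)OCC(C)C)c([C@H](C)/C=C/C)c(OCc2ccccc2)c1OCc1ccccc1
F7 | step 9 | primary alcohol, the C4-propenyl analogue of 16 | COC(=O)c1cc([C@@H](/C=C/C)[C@@H](C)CO)c([C@H](C)/C=C/C)c(OCc2ccccc2)c1OCc1ccccc1
F8 | step 9 | primary bromide, the C4-propenyl analogue of 17 | COC(=O)c1cc([C@@H](/C=C/C)[C@@H](C)CBr)c([C@H](C)/C=C/C)c(OCc2ccccc2)c1OCc1ccccc1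
F9 | step 9 | bis-propenyl diene, the C4-propenyl analogue of 23 | COC(=O)c1cc([C@@H](/C=C/C)[C@@H](C)CCC[C@H](C)COCc2ccccc2)c([C@H](C)/C=C/C)c(OCc2ccccc2)c1OCc1ccccc1
F10 | step 15 | (S)-4-(benzyloxy)-3-methylbutan-1-ol | OCC[C@H](C)COCc1ccccc1
F11 | step 15 | (S)-[(4-bromo-2-methylbutoxy)methyl]benzene | BrCC[C@H](C)COCc1ccccc1
F12 | step 15 | alkylzinc bromide from 17 | COC(=O)c1cc([C@@H](C=C)[C@@H](C)C[Zn]Br)c([C@H](C)/C=C/C)c(OCc2ccccc2)c1OCc1ccccc1
F13 | step 4 | 5-bromo-2,3-dihydroxybenzoic acid | OC(=O)c1cc(Br)cc(O)c1O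
F14 | step 4 | 6-bromo-8-hydroxy-2,2-dimethyl-4H-1,3-benzodioxin-4-one | CC1(C)OC(=O)c2cc(Br)cc(O)c2O1
F15 | step 4 | 6-bromo-2,2-dimethyl-8-{[(2S,3E)-pent-3-en-2-yl]oxy}-4H-1,3-benzodioxin-4-one | CC1(C)OC(=O)c2cc(Br)cc(O[C@@H](C)/C=C/C)c2O1
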